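**Retrosynthetic overview**
1. Feature: ring B (C5–C10) of this labdane carries oxygen on C6 and C7, methyl on C8 and C10, and the C11 chain on C9. This is the substitution pattern of 3-methoxy-2,6-dimethyl-1,4-benzoquinone with C6 and C9 as the carbonyl carbons, so ring B enters ready-made.
2. Ring A is closed second. C1–C10 and C4–C5 are cut back to 4-methylpenta-1,3-diene and the free C5=C10 quinone alkene (enantioselective Diels–Alder, then C5 epimerisation to the trans-decalin).
3. C6–OH comes from α-face hydride. C9–C11 comes from allyl addition to the C9 vinylogous ester with transposition to the 8-en-7-one. C9–H (metal–ammonia), C8–OH (Rubottom) and C7–OH (hydride) are then all delivered from the α face.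
4. The diene grows from the allyl group: C12=C13 by cross-metathesis to an alkenylboronate, C13–C14 by Suzuki coupling. O7 is acetylated last.

Key step: step 3

Assumption: labdane numbering is used for every intermediate (quinone C1–C6 = C9, C8, C7, C6, C5, C10), and the (R) antipode of the step 3 catalyst is assigned from the accepted binding model of protonated oxazaborolidines; the absolute sense must be checked on the trans-fused adduct, and the (S) antipode is equally available.

**Step 1**
Reactants: 1 2,6-dimethyl-1,4-benzoquinone
Product: 3 3-bromo-2,6-dimethyl-1,4-benzoquinone, via trans-dibromide 2 (not isolated)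
Conditions: Br2 (1.0 equiv), AcOH, 20 °C, dark; then NaOAc (1.5 equiv), 20 → 50 °C
Reagents that add atoms: bromine, BrBr
Why: Electrophilic anti addition of bromine to one of the two equivalent quinone alkenes, followed by E1cB loss of HBr (C3–H is α to C4=O), returns the quinone with bromine on the future C7, and the stereocentres of 2 vanish.

**Step 2**
Reactants: 3 3-bromo-2,6-dimethyl-1,4-benzoquinone
Product: 4 3-methoxy-2,6-dimethyl-1,4-benzoquinone
Conditions: NaOMe (1.05 equiv), MeOH, −20 → 0 °C; AcOH quench
Reagents that add atoms: sodium methoxide, C[O-].[Na+]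
Why: Conjugate addition–elimination on a haloquinone: attack at the bromine-bearing carbon is made irreversible by loss of bromide, whereas addition at the free C–H position is reversible, and low temperature with a short contact time spares the base-sensitive methylquinone.

**Step 3**
Reactants: 4 3-methoxy-2,6-dimethyl-1,4-benzoquinone; 5 4-methylpenta-1,3-diene
Product: 7 trans-fused (5α-H,10β-CH3)-7-methoxy-4,4,8,10-tetramethyldecalin-2,7-diene-6,9-dione, via cis-fused adduct 6 (not isolated)
Conditions: (R)-1-(2-methylphenyl)-3,3-diphenyltetrahydro-1H,3H-pyrrolo[1,2-c][1,3,2]oxazaborole (20 mol %), (CF3SO2)2NH (17 mol %), 5 (5 equiv, freed of 2-methylpenta-1,3-diene with maleic anhydride and distilled), CH2Cl2, −40 → 0 °C; Et3N quench; then DBU (0.3 equiv), CH2Cl2, 23 °C, Ar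
Reagents that add atoms: none
Why: The protonated oxazaborolidine binds the lone pair of O6 that lies beside C5–H, the only carbonyl lone pair of 4 with no methyl or methoxy neighbour and the carbonyl that is not weakened as a vinylogous ester, so C10 becomes the most electrophilic alkene carbon and a concerted but very asynchronous [4+2] cycloaddition follows in which the nucleophilic CH2 terminus of 5 (C1) bonds to C10 ahead of C4–C5. The closest known reaction type is the oxazaborolidinium-catalysed enantioselective Diels–Alder reaction of di- and trisubstituted 1,4-benzoquinones, combined with the classical base equilibration of angular-methyl quinone adducts, whose aromatisation is blocked by the quaternary C10. Ring A closes as the six-membered ring of this intermolecular cycloaddition, both new bonds being made suprafacially on one face of the quinone. C10 is set by the catalyst, whose phenyl group covers the β face so that the diene enters from the α face and leaves the methyl group β, whereas C5 is first cis (5β-H in 6) and is then inverted by DBU through the C5=C6 dienolate to the more stable trans-fused 5α-H isomer 7 under control of the fixed C10 centre. Site selectivity for C5=C10 over C7=C8 is secured by the donor methoxy group and the full substitution of C7=C8, and the orientation by the C10/C1 polarity match together with the steric cost of joining the two fully substituted carbons C4 and C10. Because the Z-methyl group of 5 disfavours the s-cis form, the diene is used in excess, the acid is kept below the amount of oxazaborolidine to limit cationic oligomerisation, and a long reaction time is allowed.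

**Step 4**
Reactants: 7 trans-fused dienedione
Product: 8 trans-fused (5α-H,10β-CH3)-7-methoxy-4,4,8,10-tetramethyldecalin-7-ene-6,9-dione
Conditions: H2 (1 atm), 10% Pd/C, EtOAc, 23 °C
Reagents that add atoms: none
Why: Heterogeneous catalytic hydrogenation saturates the cis-disubstituted C2=C3 alkene, while the tetrasubstituted push–pull C7=C8 alkene stays inert, and no stereocentre is formed or touched.

**Step 5**
Reactants: 8 trans-fused enedione
Product: 9 6β-hydroxy-7-methoxy-4,4,8,10-tetramethyl-trans-decalin-7-en-9-one
Conditions: NaBH4, CeCl3·7H2O, MeOH, −78 → −40 °C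
Reagents that add atoms: none
Why: Luche 1,2-reduction picks the C6 ketone, the only carbonyl that is neither a vinylogous ester nor neopentyl, and hydride enters from the α face because the β face is closed by the syn-axial 4β- and 10β-methyl groups, which sets the axial 6β-OH.

**Step 6**
Reactants: 9 6β-hydroxy vinylogous ester; 10 allylmagnesium bromide
Product: 12 9-allyl-6β-hydroxy-4,4,8,10-tetramethyl-trans-decalin-8-en-7-one, via tertiary carbinol 11 (not isolated)
Conditions: 10 (3 equiv), THF, 0 → 23 °C; then 1 M HCl, THF, 0 → 23 °C
Reagents that add atoms: water, O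
Why: Stork–Danheiser sequence: after one equivalent has deprotonated O6–H, the very reactive allyl Grignard reagent adds 1,2 to the hindered C9 carbonyl (C9–C11 bond), and acid ionises carbinol 11 to the C7 oxocarbenium ion, whose hydrolysis gives the transposed 8-en-7-one, so the transient C9 carbinol centre is of no consequence.

**Step 7**
Reactants: 12 9-allyl-6β-hydroxy-8-en-7-one
Product: 14 9β-allyl-6β,7-bis(trimethylsilyloxy)-4,4,8,10-tetramethyl-trans-decalin-7-ene (9α-H), via dilithium enolate alkoxide 13 (not isolated)
Conditions: Li (5 equiv), NH3/THF, −78 °C, inverse addition of 12, no external proton source; isoprene; NH3 evaporated; TMSCl/Et3N (excess), THF, −78 → 0 °C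
Reagents that add atoms: chlorotrimethylsilane, C[Si](C)(C)Cl
Why: Dissolving-metal conjugate reduction: two electrons and the single proton supplied by O6–H turn the enone into the C7=C8 lithium enolate, with axial protonation of C9 from the α face (anti to 10β-CH3, side chain equatorial), the C6 oxygen being kept because it is present as a non-leaving lithium alkoxide and the isolated allyl alkene being inert, and TMSCl then traps enolate and alkoxide regiospecifically.

**Step 8**
Reactants: 14 bis-silyl enol ether
Product: 16 9β-allyl-6β,8α-dihydroxy-4,4,8β,10-tetramethyl-trans-decalin-7-one, via 8α-silyloxy ketone 15 (not isolated)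
Conditions: mCPBA (1.05 equiv), NaHCO3, CH2Cl2, −20 → 0 °C; then 48% aq HF, MeCN, 0 °C
Reagents that add atoms: 3-chloroperoxybenzoic acid, O=C(OO)c1cccc(Cl)c1
Why: Rubottom oxidation: the electron-rich tetrasubstituted silyl enol ether is epoxidised far faster than the monosubstituted allyl alkene and from the α face, since the β face is covered by 10β-CH3 and the axial 6β-OTMS, so silyl migration gives the 8α-oxygenated 8β-methyl ketone 15, from which HF removes both silyl groups under non-basic conditions that leave the α-ketol centres alone.

**Step 9**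
Reactants: 16 6β,8α-dihydroxy-7-ketone
Product: 17 9β-allyl-4,4,8β,10-tetramethyl-trans-decalin-6β,7β,8α-triol
Conditions: NaBH4, MeOH, −20 → 0 °C; aq NH4Cl
Reagents that add atoms: none
Why: Borohydride reduction of a cyclohexanone along the axial α trajectory, the β face of C7 being flanked by the axial 6β-OH and 8β-CH3, gives the equatorial 7β-alcohol.

**Step 10**
Reactants: 17 allyl triol; 18 isopropenylboronic acid pinacol ester
Product: 19 (12Z)-13-(4,4,5,5-tetramethyl-1,3,2-dioxaborolan-2-yl)-14,15-dinorlabd-12-ene-6β,7β,8α-triol
Conditions: second-generation Hoveyda–Grubbs catalyst RuCl2(SIMes)(=CH-C6H4-2-OiPr) (10 mol %), 18 (4 equiv), CH2Cl2, 40 °C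
Reagents that add atoms: none
Why: Olefin cross-metathesis of a terminal alkene with a 1,1-disubstituted alkenylboronate forms the trisubstituted C12=C13 alkene with C11 trans to the bulky boronate (formally Z), which is the geometry the E-diene needs, and it tolerates the free hydroxyls without creating a Michael acceptor that O8 could attack.

**Step 11**
Reactants: 19 alkenylboronate triol; 20 vinyl bromide
Product: 21 (12E)-labda-12,14-diene-6β,7β,8α-triol
Conditions: Pd(PPh3)4 (5 mol %), 20 (1 M in THF, 5 equiv), 2 M aq NaOH (3 equiv), THF, 50 °C, sealed tube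
Reagents that add atoms: none
Why: Suzuki–Miyaura alkenyl–alkenyl coupling on zerovalent palladium forms C13–C14 with retention of the C12=C13 geometry, giving the (E)-3-methylpenta-2,4-dienyl chain.

**Step 12**
Reactants: 21 triol diene
Product: 22 (12E)-7β-acetoxylabda-12,14-diene-6β,8α-diol (target)
Conditions: Ac2O (1.5 equiv), pyridine, 0 → 23 °C; neutral work-up
Reagents that add atoms: acetic anhydride, CC(=O)OC(C)=O
Why: Chemoselective O-acylation: 7β-OH is the only equatorial secondary hydroxyl, 6β-OH is axial and boxed in by the 4β- and 10β-methyl groups, and 8α-OH is tertiary, a selectivity well known for 6β,7β-dihydroxylated labdanes, and placing the step last avoids base-induced O7 → O6 acetyl migration.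

**Compound list**
1 | 2,6-dimethyl-1,4-benzoquinone | CC1=CC(=O)C=C(C)C1=O | starting material
2 | trans-2,3-dibromo-2,6-dimethylcyclohex-5-ene-1,4-dione (racemic, formed in the flask) | CC1=CC(=O)[C@@H](Br)[C@](C)(Br)C1=O | intermediate
3 | 3-bromo-2,6-dimethyl-1,4-benzoquinone | CC1=CC(=O)C(Br)=C(C)C1=O | intermediate
4 | 3-methoxy-2,6-dimethyl-1,4-benzoquinone | COC1=C(C)C(=O)C(C)=CC1=O | intermediate
5 | 4-methylpenta-1,3-diene | CC(C)=CC=C | starting material
6 | cis-fused adduct, (5β-H,10β-CH3)-7-methoxy-4,4,8,10-tetramethyldecalin-2,7-diene-6,9-dione (formed in the flask) | O=C1C(C)=C(OC)C(=O)[C@@H]2C(C)(C)C=CC[C@@]21C | intermediate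
7 | trans-fused (5α-H,10β-CH3)-7-methoxy-4,4,8,10-tetramethyldecalin-2,7-diene-6,9-dione | O=C1C(C)=C(OC)C(=O)[C@H]2C(C)(C)C=CC[C@@]21C | intermediate
8 | trans-fused (5α-H,10β-CH3)-7-methoxy-4,4,8,10-tetramethyldecalin-7-ene-6,9-dione | O=C1C(C)=C(OC)C(=O)[C@H]2C(C)(C)CCC[C@@]21C | intermediate
9 | 6β-hydroxy-7-methoxy-4,4,8,10-tetramethyl-trans-decalin-7-en-9-one | O=C1C(C)=C(OC)[C@@H](O)[C@H]2C(C)(C)CCC[C@@]21C | intermediate
10 | allylmagnesium bromide | C=CC[Mg]Br | starting material
11 | 9α-allyl-7-methoxy-4,4,8,10-tetramethyl-trans-decalin-7-ene-6β,9β-diol (formed in the flask as its magnesium alkoxide) | C=CC[C@]1(O)C(C)=C(OC)[C@@H](O)[C@H]2C(C)(C)CCC[C@@]21C | intermediate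
12 | 9-allyl-6β-hydroxy-4,4,8,10-tetramethyl-trans-decalin-8-en-7-one | C=CCC1=C(C)C(=O)[C@@H](O)[C@H]2C(C)(C)CCC[C@@]21C | intermediate
13 | dilithium 7-enolate 6β-alkoxide of the 9β-allyl-9α-H ketone (formed in the flask) | [Li+].[Li+].C=CC[C@H]1C(C)=C([O-])[C@@H]([O-])[C@H]2C(C)(C)CCC[C@@]21C | intermediate
14 | 9β-allyl-6β,7-bis(trimethylsilyloxy)-4,4,8,10-tetramethyl-trans-decalin-7-ene | C=CC[C@H]1C(C)=C(O[Si](C)(C)C)[C@@H](O[Si](C)(C)C)[C@H]2C(C)(C)CCC[C@@]21C | intermediate
15 | 9β-allyl-6β,8α-bis(trimethylsilyloxy)-4,4,8β,10-tetramethyl-trans-decalin-7-one (formed in the flask) | C=CC[C@H]1[C@](C)(O[Si](C)(C)C)C(=O)[C@@H](O[Si](C)(C)C)[C@H]2C(C)(C)CCC[C@@]21C | intermediate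
16 | 9β-allyl-6β,8α-dihydroxy-4,4,8β,10-tetramethyl-trans-decalin-7-one | C=CC[C@H]1[C@](C)(O)C(=O)[C@@H](O)[C@H]2C(C)(C)CCC[C@@]21C | intermediate
17 | 9β-allyl-4,4,8β,10-tetramethyl-trans-decalin-6β,7β,8α-triol | C=CC[C@H]1[C@](C)(O)[C@@H](O)[C@@H](O)[C@H]2C(C)(C)CCC[C@@]21C | intermediate
18 | isopropenylboronic acid pinacol ester | C=C(C)B1OC(C)(C)C(C)(C)O1 | starting material
19 | (12Z)-13-(pinacolatoboryl)-14,15-dinorlabd-12-ene-6β,7β,8α-triol | CC3(C)OB(OC3(C)C)/C(C)=C/C[C@H]1[C@](C)(O)[C@@H](O)[C@@H](O)[C@H]2C(C)(C)CCC[C@@]21C | intermediate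
20 | vinyl bromide | C=CBr | starting material
21 | (12E)-labda-12,14-diene-6β,7β,8α-triol | C=C/C(C)=C/C[C@H]1[C@](C)(O)[C@@H](O)[C@@H](O)[C@H]2C(C)(C)CCC[C@@]21C | intermediate
22 | (12E)-7β-acetoxylabda-12,14-diene-6β,8α-diol | C=C/C(C)=C/C[C@H]1[C@](C)(O)[C@@H](OC(C)=O)[C@@H](O)[C@H]2C(C)(C)CCC[C@@]21C | target

**Total step count:** 12.
**Longest linear sequence:** 12 steps (1 → 22); 5, 10, 18 and 20 are purchased.

**Steps most likely to fail**

1. Step 3.
   - What may go wrong: the cycloaddition may be too slow because the s-cis form of the diene is poorly populated. The strong acid may oligomerise the diene. Facial discrimination on a trisubstituted quinone alkene may be insufficient. The cis/trans equilibration at C5 may stop short.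
   - Fallback, from 4 and 5: asymmetric catalysis is given up in favour of resolution. The cycloaddition is run without any acid at about 13 kbar (CH2Cl2, 23–40 °C), giving the racemic cis-fused adduct F1. DBU equilibrates it to the racemic trans-fused enedione F2. This is resolved by preparative chromatography on an amylose carbamate chiral phase. The (5α-H,10β-CH3) enantiomer is 7, where the route is rejoined.

2. Step 7.
   - What may go wrong: electron transfer may expel the axial C6 oxygen, which is aligned with the ketyl π system. Deprotonation at the doubly activated C11 may leave an unreducible dienolate. The hindered C6 alkoxide may silylate incompletely.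
   - Fallback, from 12: electron transfer is replaced by hydride transfer. O6 is silylated (TMSOTf, 2,6-lutidine, CH2Cl2, −78 °C) to the 6-O-trimethylsilyl enone F3. Copper hydride conjugate reduction (Cu(OAc)2·H2O, 1,2-bis(diphenylphosphino)benzene, polymethylhydrosiloxane, t-BuOH, toluene) delivers hydrogen to C9 from the open α face and gives the saturated 8α-methyl 7-ketone F4. Soft enolisation (TMSOTf, Et3N) can remove only the axial 8β-H, because the 6α-H is equatorial. This gives 14, where the route is rejoined.

3. Step 10.
   - What may go wrong: the 1,1-disubstituted boronate partner may convert poorly. Compound 17 may homodimerise, the allyl alkene may migrate through ruthenium hydrides, or the alkene geometry may erode.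
   - Fallback, from 17: metathesis and cross-coupling are replaced by carbonyl olefination. Ozonolysis (O3, CH2Cl2/MeOH, −78 °C; Me2S) gives the C12 aldehyde, which closes on O8 and is handled as the 8α,12-lactol F5. Wittig reaction with 2-(triphenylphosphoranylidene)propanal (toluene, 90 °C) opens it to the (12E)-enal triol F6. To forestall re-closure of O8 onto C12, F6 is methylenated at once with Ph3P=CH2 (excess, THF, −78 °C). This gives 21, where the route is rejoined, bypassing 19 and step 11.

**Further compounds**
F1 | step 3 | racemic cis-fused adduct | O=C1C(C)=C(OC)C(=O)[C@@H]2C(C)(C)C=CC[C@@]21C.O=C1C(C)=C(OC)C(=O)[C@H]2C(C)(C)C=CC[C@]21C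
F2 | step 3 | racemic trans-fused enedione | O=C1C(C)=C(OC)C(=O)[C@H]2C(C)(C)C=CC[C@@]21C.O=C1C(C)=C(OC)C(=O)[C@@H]2C(C)(C)C=CC[C@]21C
F3 | step 7 | 9-allyl-6β-trimethylsilyloxy-4,4,8,10-tetramethyl-trans-decalin-8-en-7-one | C=CCC1=C(C)C(=O)[C@@H](O[Si](C)(C)C)[C@H]2C(C)(C)CCC[C@@]21C
F4 | step 7 | 9β-allyl-8α-methyl-6β-trimethylsilyloxy-4,4,10-trimethyl-trans-decalin-7-one | C=CC[C@H]1[C@H](C)C(=O)[C@@H](O[Si](C)(C)C)[C@H]2C(C)(C)CCC[C@@]21C
F5 | step 10 | 8α,12-epoxy-13,14,15,16-tetranorlabdane-6β,7β,12-triol (lactol, C12 epimers) | OC1C[C@H]2[C@](C)(O1)[C@@H](O)[C@@H](O)[C@H]3C(C)(C)CCC[C@@]32C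
F6 | step 10 | (12E)-6β,7β,8α-trihydroxy-15-norlabd-12-en-14-al | O=C/C(C)=C/C[C@H]1[C@](C)(O)[C@@H](O)[C@@H](O)[C@H]2C(C)(C)CCC[C@@]21C
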